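The ratio I carry is the standing odds of a substrate molecule: the part of the charge gone, divided by the part left. From the last reading of Sunday's run, these odds are 0.855.

- Sunday's: substrate 1.7 M; gas 200 mM (held); run made earlier
- flask: substrate 0.86 M; gas 200 mM (held); time 25 min

Sunday's run (percent of the substrate charged)

| time / min | substrate / % | product / % |
|---|---|---|
| 0.417 | 73.9 | 15.1 |
| 0.833 | 62.2 | 25.5 |
| 1.33 | 56.6 | 30.3 |
| 2.50 | 54.1 | 33.1 |
| 5.00 | 53.9 | 32.7 |

(readings scatter by 0.3 percentage points)

- at the start none of the gas is in solution

1. part of the substrate gone at 25 min
2. the product standing at 25 min, as a percentage of the substrate charged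
3. the adduct standing at 25 min, as a percentage of the substrate charged

I follow one molecule through Sunday's run in slow motion, taking adduct as what the balance leaves. In the first instants, at 0.417 min, substrate is down to 73.9% and the odds are 0.353. Adduct stands at 11.0% and product at 15.1%, and I treat adduct as the fork, where a molecule either goes on to product or goes back. In the middle, at 1.33 min, the odds have reached 0.767, and I expect the traffic back towards substrate to matter next. At the end of Sunday's run the climb has stopped as far as the readings can tell: substrate reads 54.1% at 2.50 min and 53.9% at 5.00 min, a step smaller than the scatter of 0.3 percentage points.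

The new flask holds 0.86 M of substrate against Sunday's 1.7 M, with gas held at the same 200 mM. I take it that one molecule's chances at each fork are not changed by how many others were charged, a pseudo-first-order picture. The asked 25 min is ten times the time of the first flat reading. So the odds carry over, and my reckoning gives a conversion of 46.1%, with product 32.7% and adduct 13.4%.

The forecast says 46.1%, 32.9% and 13.2%, on the ground that “percentages should not depend on the substrate charge”. Its product stands 0.2 points above my reading.

The flask gives 46.1%, 32.9% and 13.2%, which agrees with the forecast.

    substrate + coupling partner ⇌ adduct (K = 2.20 L mol⁻¹, k = 1.20 L mol⁻¹ s⁻¹)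
    adduct ⇌ product (K = 2.50, k = 0.120 s⁻¹)
    2 coupling partner → homo dimer (k = 0.580 L mol⁻¹ s⁻¹)
    gas ⇌ coupling partner, rate k4*(csat - [coupling partner]) (kL = 0.160 s⁻¹)

At the asked time the odds in this flask come to 0.855, and in the neighbour flask with 1.5 M of substrate to 0.854; coupling partner stands at 0.111 M in this flask and at 0.111 M in the neighbour. The main reason substrate stays is the way back from adduct to substrate and coupling partner. With that way struck out, the conversion of this flask goes from 46.1% to 100%.

The readings were generated by integration on assumed constants; noise was put on by code.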